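The dusk run and the spring run differ in c(impurity), yet their last readings look alike, and two chemists dispute what this means for delta and gamma.

all flasks: left-handed substrate 0.25 M; right-handed substrate 0.25 M; gas 16 mM (held); free catalyst 0.19 mol%
- dusk: impurity 0.10 mM; run made earlier
- spring: impurity 0.16 mM; run made earlier
- delta: impurity 0.20 mM; time 20 h
- gamma: impurity 0.12 mM; time 20 h

| run | time / h | left-handed product / % | right-handed product / % |
|---|---|---|---|
| dusk | 0.833 | 0.1 | 1.5 |
| dusk | 1.33 | 0 | 2.5 |
| dusk | 2.00 | 0.3 | 2.3 |
| dusk | 3.00 | 2.3 | 3.7 |
| dusk | 4.00 | 0 | 4.2 |
| dusk | 6.00 | 2.3 | 6.1 |
| dusk | 10.0 | 1.4 | 7.6 |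
| spring | 0.833 | 0.5 | 1.0 |
| spring | 1.33 | 0.2 | 0 |
| spring | 2.00 | 0.8 | 0.7 |
| spring | 3.00 | 0.7 | 2.6 |
| spring | 4.00 | 2.0 | 5.5 |
| spring | 6.00 | 1.1 | 4.1 |
| spring | 10.0 | 1.5 | 8.2 |

(each reading ± 1 percentage point)

- free catalyst is single-handed; left-handed substrate and right-handed substrate are mirror images of each other, charged as a racemate, each of them at the stated concentration
- at the start none of reagent is dissolved
- the numbers in the tables scatter with a standard deviation of 1 percentage point
- reactions considered so far: free catalyst + left-handed substrate <-> catalyst intermediate A; free catalyst + right-handed substrate <-> catalyst intermediate B; reagent + catalyst intermediate A -> free catalyst + left-handed product; reagent + catalyst intermediate B -> free catalyst + right-handed product; 2 reagent -> homo dimer; gas <-> reagent; free catalyst + impurity -> spent catalyst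
- an excess is below zero if the other one leads

- which of the two ends with the higher excess of left-handed product over right-handed product in the product ("neither" if they lie within 2 percentage points) (delta / gamma / neither)
- excess of left-handed product over right-handed product in the product at the end, delta
- excess of left-handed product over right-handed product in the product at the end, gamma

The free catalyst charged is 0.475 mM. If impurity takes it one for one, delta keeps 57.9% of it and gamma 74.7%.

The first chemist says the excess belongs to the catalyst, since impurity removes catalyst from both paths alike. The two readings at 10.0 h sum to 2.90% left-handed product and 15.8% right-handed product, an excess of −69.0%, and she would keep that figure.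

The second answers that the excess slides as right-handed substrate is used up. Scaling the runs by time and by surviving catalyst, using 78.9% for dusk and 66.3% for spring, he expects 12.6% right-handed product in delta and 16.3% in gamma. So he expects the two flasks to part.

I weigh the slide in logarithms. If both substrates compete for the same free catalyst, each at a rate proportional to its own concentration, they lose powers of ten in a fixed proportion. That proportion, the logarithm of the fraction of right-handed substrate left over the logarithm of the fraction of left-handed substrate left, is the selectivity factor s.

Each summed pair is also the mean reading referred to one substrate's charge, so the logarithms of the fractions left are −0.0747 and −0.0128, and 5.84 is my reading of s. It is rough, since each left-handed value scatters by 1 percentage point.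

Dividing the logarithm of each flask's fraction of right-handed substrate left by s gives the same logarithm for left-handed substrate, and so I reckon −67.7% for delta and −66.6% for gamma, 1.1 points apart against a margin of 2 points.

The forecast sides with the first chemist on neither but stands higher than my delta figure, at −58% and −57%, on the ground that “It therefore changes the rate, not the selectivity”.

The simulation gives neither, with −69.9% for delta and −68.9% for gamma.

    free catalyst + left-handed substrate ⇌ catalyst intermediate A (K = 1.80 M⁻¹, k = 0.870 M⁻¹ s⁻¹)
    free catalyst + right-handed substrate ⇌ catalyst intermediate B (K = 25.0 M⁻¹, k = 12.0 M⁻¹ s⁻¹)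
    reagent + catalyst intermediate A → free catalyst + left-handed product (k = 0.680 M⁻¹ s⁻¹)
    reagent + catalyst intermediate B → free catalyst + right-handed product (k = 0.310 M⁻¹ s⁻¹)
    2 reagent → homo dimer (k = 0.00530 M⁻¹ s⁻¹)
    gas ⇌ reagent, rate k6*(csat - [reagent]) (kL = 0.00130 s⁻¹)
    free catalyst + impurity → spent catalyst (k = 120 M⁻¹ s⁻¹)

In delta, s turns 74% of right-handed substrate left into 95.0% of left-handed substrate left, and the flask holds 95%. In its neighbour with 0.76 mol% of free catalyst, 3.5% gives 56.3% against a simulated 59%, at an excess of −40.3%. The second chemist's parting appears late: at 200 h, delta stands at −7.59% and gamma at −2.90%. At 9.48 h in delta, catalyst intermediate A falls back 52 times faster than it goes on, while the forward steps favour right-handed substrate 12 to one.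

The runs come from a simulation for substances that don't exist, noise included.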